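The carbocycle is closed last, between C8a (the oxygen-bearing β-carbon of the γ-pyranone ring) and the carbinol carbon C8. The key step is a ring-closing Nozaki–Hiyama–Kishi reaction of a 2-iodo-4-pyranone with an aldehyde: in one operation it forms the six-membered ring, completes the bicyclo[4.3.1] core, sets C8 and delivers the target. It exploits that C8a is a vinylogous acyl carbon able to carry iodide and that the 1,5-benzodioxepine ring holds the C5 pyranonyl and C7 formyl groups cis. The precursor is this all-cis dioxepine, built from D-glucose-derived 2,4-O-benzylidene-D-erythrose (C6, C7) by Grignard addition (C5), Mitsunobu inversion (C7–O) and intramolecular SNAr (C5–O).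

Key step: step 16

Remark on numbering: C2–C8a denote the carbons of the tetrahydrochromone unit of the target and primed locants the 6,7-dioxygenated 2-(2-phenylethyl)chromone unit; these locants are used for all intermediates. "The dioxepine" (21–27) is the 1,5-benzodioxepine ring O5–C5–C6–C7–O7 fused at C7'/C6' of that chromone.
Remark on the chemistry: compounds 1, 2, 6, 9 and 10 are assumed to be catalogue chemicals; iodination of 4 is assumed to occur at C3, the α-carbon flanked by the sulfur-bearing carbon.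

Step 1
Reactants: 1 4,4-bis(methylsulfanyl)but-3-en-2-one; 2 3-(4-methoxyphenyl)propanoyl chloride
Product: 4 2-[2-(4-methoxyphenyl)ethyl]-6-(methylsulfanyl)-4H-pyran-4-one, via acyclic 1,3-diketone 3 (not isolated)
Conditions: LiN(SiMe3)2 (2 equiv) on 1 (2 equiv), THF, −78 °C; 2 (1 equiv), −78 → 0 °C; then CF3CO2H, CH2Cl2, rt
Reagents that add atoms: none
Why: The kinetic lithium enolate of the methyl ketone is C-acylated by the acid chloride (Claisen-type acylation), and the 1,3-diketone closes under acid by 6-endo addition of its enol oxygen to the ketene dithioacetal carbon with loss of methanethiol, the usual α-oxoketene dithioacetal entry to 2-(methylsulfanyl)-4-pyranones.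

Step 2
Reactants: 4 2-[2-(4-methoxyphenyl)ethyl]-6-(methylsulfanyl)-4H-pyran-4-one
Product: 5 3-iodo-6-[2-(4-methoxyphenyl)ethyl]-2-(methylsulfanyl)-4H-pyran-4-one
Conditions: N-iodosuccinimide, cat. CF3CO2H, MeCN, 0 °C → rt
Reagents that add atoms: N-iodosuccinimide O=C1CCC(=O)N1I
Why: Electrophilic iodination should occur at C3, the α-carbon that is β to both the ring oxygen and the sulfur donor and so the most nucleophilic position of the push–pull pyranone.

Step 3
Reactants: 6 4,6-O-benzylidene-D-glucopyranose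
Product: 7 2,4-O-benzylidene-D-erythrose [(2R,4R,5R)-5-hydroxy-2-phenyl-1,3-dioxane-4-carbaldehyde]
Conditions: NaIO4 (2.1 equiv), NaHCO3, H2O/dioxane, 0 °C → rt
Reagents that add atoms: none
Why: Malaprade periodate cleavage of the C1–C2 and C2–C3 glycol bonds (the O5 formate first formed is hydrolysed) leaves C3–C6 of D-glucose as protected D-erythrose, so that C6 and C7 of the target come from the chiral pool.

Step 4
Reactants: 7 2,4-O-benzylidene-D-erythrose
Product: 8 (2R,4R,5R)-2-phenyl-5-(triethylsilyloxy)-1,3-dioxane-4-carbaldehyde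
Conditions: Et3SiCl, imidazole, DMF, 0 °C
Reagents that add atoms: chlorotriethylsilane CC[Si](Cl)(CC)CC
Why: Routine silylation of the only free hydroxyl group unravels the hemiacetal dimer of 7 and gives the monomeric aldehyde.

Step 5
Reactants: 9 1-(5-bromo-4-fluoro-2-hydroxyphenyl)ethanone; 10 3-phenylpropanoyl chloride
Product: 12 6-bromo-7-fluoro-2-(2-phenylethyl)-4H-chromen-4-one, via chromone 1,3-diketone 11 (not isolated)
Conditions: LiN(SiMe3)2 (3 equiv), THF, −78 → −10 °C; 10, −78 °C → rt; then cat. H2SO4, AcOH, 95 °C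
Reagents that add atoms: none
Why: C-acylation of the ketone enolate of the phenoxide dianion gives the Baker–Venkataraman-type 1,3-diketone directly, which cyclodehydrates under acid to the chromone.

Step 6
Reactants: 12 6-bromo-7-fluoro-2-(2-phenylethyl)-4H-chromen-4-one
Product: 14 7-fluoro-6-hydroxy-2-(2-phenylethyl)-4H-chromen-4-one, via pinacol boronate 13 (not isolated)
Conditions: bis(pinacolato)diboron, PdCl2(dppf) (dppf = 1,1'-bis(diphenylphosphino)ferrocene), KOAc, dioxane, 90 °C; then H2O2, NaHCO3, THF/H2O, 0 °C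
Reagents that add atoms: hydrogen peroxide OO
Why: Miyaura borylation of the aryl bromide followed by oxidation of the C–B bond gives the C6' phenol without touching the C7' fluorine needed later.

Step 7
Reactants: 5 3-iodo-6-[2-(4-methoxyphenyl)ethyl]-2-(methylsulfanyl)-4H-pyran-4-one; 8 (2R,4R,5R)-2-phenyl-5-(triethylsilyloxy)-1,3-dioxane-4-carbaldehyde
Product: 17 3-{(R)-(tert-butyldimethylsilyloxy)[(2R,4S,5R)-2-phenyl-5-(triethylsilyloxy)-1,3-dioxan-4-yl]methyl}-6-[2-(4-methoxyphenyl)ethyl]-2-(methylsulfanyl)-4H-pyran-4-one, via pyranonylmagnesium chloride 15 (not isolated), via chloromagnesium alkoxide 16 (not isolated)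
Conditions: iPrMgCl·LiCl, THF, −40 °C; then 8 precomplexed with MgBr2·OEt2, CH2Cl2, −78 → −30 °C; then tBuMe2SiOTf, 2,6-lutidine, −78 → 0 °C
Reagents that add atoms: tert-butyldimethylsilyl trifluoromethanesulfonate CC(C)(C)[Si](C)(C)OS(=O)(=O)C(F)(F)F
Why: Iodine–magnesium exchange gives the pyranonyl Grignard reagent, whose addition to the aldehyde under Cram-chelate control (magnesium bridging the aldehyde oxygen and ring oxygen O6) forms the C4a–C5 bond and the 5,6-syn (5R) carbinol, trapped in situ as its silyl ether.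

Step 8
Reactants: 17 bis-silyl ether (5R)
Product: 18 3-{(R)-(tert-butyldimethylsilyloxy)[(2R,4R,5R)-5-hydroxy-2-phenyl-1,3-dioxan-4-yl]methyl}-6-[2-(4-methoxyphenyl)ethyl]-2-(methylsulfanyl)-4H-pyran-4-one
Conditions: pyridinium p-toluenesulfonate (cat.), MeOH/CH2Cl2, 0 °C
Reagents that add atoms: none
Why: Acid-catalysed methanolysis removes the secondary triethylsilyl ether much faster than the hindered tert-butyldimethylsilyl ether or the benzylidene acetal.

Step 9
Reactants: 18 C7 alcohol; 14 7-fluoro-6-hydroxy-2-(2-phenylethyl)-4H-chromen-4-one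
Product: 19 3-{(R)-(tert-butyldimethylsilyloxy)[(2R,4R,5S)-5-{[7-fluoro-4-oxo-2-(2-phenylethyl)-4H-chromen-6-yl]oxy}-2-phenyl-1,3-dioxan-4-yl]methyl}-6-[2-(4-methoxyphenyl)ethyl]-2-(methylsulfanyl)-4H-pyran-4-one
Conditions: PPh3, diisopropyl azodicarboxylate, toluene, 0 °C → rt
Reagents that add atoms: none
Why: Mitsunobu etherification with the acidic phenol proceeds by SN2 at C7 of the 1,3-dioxan-5-ol (axial approach is not blocked by syn-axial hydrogens) and so inverts C7 to the configuration of the target.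

Step 10
Reactants: 19 C7 aryl ether
Product: 21 dioxepine sulfide (5R,6S,7S; O6/O8 benzylidene acetal; pyranone C8a–SMe), via tetrabutylammonium C5 alkoxide 20 (not isolated)
Conditions: Bu4NF, THF, 0 → 50 °C
Reagents that add atoms: none
Why: Fluoride removes the silyl group and the C5 alkoxide displaces the C7' fluorine, activated by the para chromone carbonyl, in an intramolecular SNAr reaction that closes the seven-membered dioxepine ring with retention at C5, while the acetal keeps O6 and O8 from forming a six-membered ether.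

Step 11
Reactants: 21 dioxepine sulfide
Product: 22 dioxepine sulfone (5R,6S,7S; pyranone C8a–SO2Me)
Conditions: 3-chloroperbenzoic acid (2.2 equiv), NaHCO3, CH2Cl2, 0 °C → rt
Reagents that add atoms: 3-chloroperbenzoic acid O=C(OO)c1cccc(Cl)c1
Why: Peracid oxidation takes the vinylogous thioester sulfur to the sulfone, the electron-poor enones and aryl ethers being inert.

Step 12
Reactants: 22 dioxepine sulfone
Product: 23 dioxepine stannane (5R,6S,7S; pyranone C8a–SnBu3)
Conditions: Bu3SnH, azobisisobutyronitrile (cat.), toluene, 100 °C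
Reagents that add atoms: tributyltin hydride CCCC[SnH](CCCC)CCCC
Why: Radical stannyldesulfonylation, in which the tributyltin radical adds ipso to C8a and the α-keto radical expels the methanesulfonyl radical, is an established way to turn alkenyl sulfones into alkenylstannanes.

Step 13
Reactants: 23 dioxepine stannane
Product: 24 dioxepine iodide (5R,6S,7S; pyranone C8a–I)
Conditions: I2, CH2Cl2, 0 °C
Reagents that add atoms: iodine II
Why: Ipso iododestannylation of the alkenylstannane gives the 2-iodo-4-pyranone.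

Step 14
Reactants: 24 dioxepine iodide
Product: 25 iodo diol (5R,6S,7S; free 6-OH and C8H2OH)
Conditions: AcOH/H2O (4:1), 45 °C
Reagents that add atoms: none
Why: Mild aqueous acid hydrolyses the benzylidene acetal and frees O6 and O8 without ionising the aryl ethers.

Step 15
Reactants: 25 iodo diol
Product: 26 iodo aldehyde (5R,6S,7R; free 6-OH and C8 formyl group)
Conditions: TEMPO (cat.), PhI(OAc)2, CH2Cl2, rt; used crude
Reagents that add atoms: none
Why: The oxoammonium oxidation (TEMPO with PhI(OAc)2) converts the primary C8 alcohol into the aldehyde much faster than the secondary C6 alcohol, under neutral conditions that should not epimerise C7.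

Step 16
Reactants: 26 iodo aldehyde
Product: 28 (+)-4'-methoxyaquisinenone G (5R,6S,7R,8S), via alkenylchromium dichloride 27 (not isolated)
Conditions: CrCl2 (8 equiv), NiCl2 (2 mol %), degassed DMF, rt, 0.005 M
Reagents that add atoms: none
Why: NiCl2 is reduced by CrCl2 to zerovalent nickel, which adds oxidatively to the C8a–I bond of the 2-iodo-4-pyranone (a vinylogous acyl iodide), and transmetalation gives the trivalent alkenylchromium species 27, which adds intramolecularly to the C8 aldehyde. This is the Nozaki–Hiyama–Kishi reaction in its ring-closing form, well known for iodoalkenes and β-iodoenones. The six-membered carbocycle C4a–C5–C6–C7–C8–C8a closes by a 6-exo-trig carbonyl addition, which completes the bicyclo[4.3.1] core because C5 and C7 are already cis on the dioxepine ring. C8 is set by the substrate: the carbonyl oxygen should take the pseudoaxial position, anti to the C7–O bond (dipole minimisation), syn-axial to the free 6-OH that can bridge it through chromium, and away from O1 (no allylic 1,2-strain), which gives the 8S alcohol trans to O7. The step needs chemoselective activation of the single C–I bond (no other halide is present, and free hydroxyl groups, the chromone and the aryl ethers are tolerated by CrCl2) and high dilution to suppress intermolecular addition.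

Compound list

1 | 4,4-bis(methylsulfanyl)but-3-en-2-one | CC(=O)C=C(SC)SC | starting material
2 | 3-(4-methoxyphenyl)propanoyl chloride | COc1ccc(CCC(Cl)=O)cc1 | starting material
3 | 7-(4-methoxyphenyl)-1,1-bis(methylsulfanyl)hept-1-ene-3,5-dione | COc1ccc(CCC(=O)CC(=O)C=C(SC)SC)cc1 | intermediate
4 | 2-[2-(4-methoxyphenyl)ethyl]-6-(methylsulfanyl)-4H-pyran-4-one | COc1ccc(CCc2cc(=O)cc(SC)o2)cc1 | intermediate
5 | 3-iodo-6-[2-(4-methoxyphenyl)ethyl]-2-(methylsulfanyl)-4H-pyran-4-one | COc1ccc(CCc2cc(=O)c(I)c(SC)o2)cc1 | intermediate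
6 | 4,6-O-benzylidene-D-glucopyranose (anomeric mixture) | OC1[C@H](O)[C@@H](O)[C@@H]2O[C@H](c3ccccc3)OC[C@H]2O1 | starting material
7 | 2,4-O-benzylidene-D-erythrose, (2R,4R,5R)-5-hydroxy-2-phenyl-1,3-dioxane-4-carbaldehyde | O=C[C@@H]1O[C@H](c2ccccc2)OC[C@H]1O | intermediate
8 | (2R,4R,5R)-2-phenyl-5-(triethylsilyloxy)-1,3-dioxane-4-carbaldehyde | O=C[C@@H]1O[C@H](c2ccccc2)OC[C@H]1O[Si](CC)(CC)CC | intermediate
9 | 1-(5-bromo-4-fluoro-2-hydroxyphenyl)ethanone | CC(=O)c1cc(Br)c(F)cc1O | starting material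
10 | 3-phenylpropanoyl chloride | O=C(Cl)CCc1ccccc1 | starting material
11 | 1-(5-bromo-4-fluoro-2-hydroxyphenyl)-5-phenylpentane-1,3-dione | O=C(CCc1ccccc1)CC(=O)c1cc(Br)c(F)cc1O | intermediate
12 | 6-bromo-7-fluoro-2-(2-phenylethyl)-4H-chromen-4-one | O=c1cc(CCc2ccccc2)oc2cc(F)c(Br)cc12 | intermediate
13 | 7-fluoro-2-(2-phenylethyl)-6-(4,4,5,5-tetramethyl-1,3,2-dioxaborolan-2-yl)-4H-chromen-4-one | O=c1cc(CCc2ccccc2)oc2cc(F)c(B3OC(C)(C)C(C)(C)O3)cc12 | intermediate
14 | 7-fluoro-6-hydroxy-2-(2-phenylethyl)-4H-chromen-4-one | O=c1cc(CCc2ccccc2)oc2cc(F)c(O)cc12 | intermediate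
15 | {6-[2-(4-methoxyphenyl)ethyl]-2-(methylsulfanyl)-4-oxo-4H-pyran-3-yl}magnesium chloride | COc1ccc(CCc2cc(=O)c([Mg]Cl)c(SC)o2)cc1 | intermediate
16 | chloromagnesium alkoxide of the (5R) adduct of 15 and 8 | Cl[Mg]O[C@H](c1c(SC)oc(CCc2ccc(OC)cc2)cc1=O)[C@@H]3O[C@H](c4ccccc4)OC[C@H]3O[Si](CC)(CC)CC | intermediate
17 | 3-{(R)-(tert-butyldimethylsilyloxy)[(2R,4S,5R)-2-phenyl-5-(triethylsilyloxy)-1,3-dioxan-4-yl]methyl}-6-[2-(4-methoxyphenyl)ethyl]-2-(methylsulfanyl)-4H-pyran-4-one | CC(C)(C)[Si](C)(C)O[C@H](c1c(SC)oc(CCc2ccc(OC)cc2)cc1=O)[C@@H]3O[C@H](c4ccccc4)OC[C@H]3O[Si](CC)(CC)CC | intermediate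
18 | 3-{(R)-(tert-butyldimethylsilyloxy)[(2R,4R,5R)-5-hydroxy-2-phenyl-1,3-dioxan-4-yl]methyl}-6-[2-(4-methoxyphenyl)ethyl]-2-(methylsulfanyl)-4H-pyran-4-one | CC(C)(C)[Si](C)(C)O[C@H](c1c(SC)oc(CCc2ccc(OC)cc2)cc1=O)[C@@H]3O[C@H](c4ccccc4)OC[C@H]3O | intermediate
19 | 3-{(R)-(tert-butyldimethylsilyloxy)[(2R,4R,5S)-5-{[7-fluoro-4-oxo-2-(2-phenylethyl)-4H-chromen-6-yl]oxy}-2-phenyl-1,3-dioxan-4-yl]methyl}-6-[2-(4-methoxyphenyl)ethyl]-2-(methylsulfanyl)-4H-pyran-4-one | CC(C)(C)[Si](C)(C)O[C@H](c1c(SC)oc(CCc2ccc(OC)cc2)cc1=O)[C@@H]3O[C@H](c4ccccc4)OC[C@@H]3Oc5cc6c(=O)cc(CCc7ccccc7)oc6cc5F | intermediate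
20 | tetrabutylammonium C5 alkoxide formed from 19 by desilylation | CCCC[N+](CCCC)(CCCC)CCCC.[O-][C@H](c1c(SC)oc(CCc2ccc(OC)cc2)cc1=O)[C@@H]3O[C@H](c4ccccc4)OC[C@@H]3Oc5cc6c(=O)cc(CCc7ccccc7)oc6cc5F | intermediate
21 | dioxepine sulfide: O5–C7' and O7–C6' ethers closed; C5 (R) bears the 6-[2-(4-methoxyphenyl)ethyl]-2-(methylsulfanyl)-4-oxo-4H-pyran-3-yl group; C6 (S) and C7 (S) lie in the (R)-benzylidene 1,3-dioxane spanning O6 and O8 | O1[C@H](c2c(SC)oc(CCc3ccc(OC)cc3)cc2=O)[C@@H]4O[C@H](c8ccccc8)OC[C@@H]4Oc5cc6c(=O)cc(CCc7ccccc7)oc6cc51 | intermediate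
22 | dioxepine sulfone: as 21 with C8a–SO2CH3 | O1[C@H](c2c(S(C)(=O)=O)oc(CCc3ccc(OC)cc3)cc2=O)[C@@H]4O[C@H](c8ccccc8)OC[C@@H]4Oc5cc6c(=O)cc(CCc7ccccc7)oc6cc51 | intermediate
23 | dioxepine stannane: as 21 with C8a–SnBu3 | O1[C@H](c2c([Sn](CCCC)(CCCC)CCCC)oc(CCc3ccc(OC)cc3)cc2=O)[C@@H]4O[C@H](c8ccccc8)OC[C@@H]4Oc5cc6c(=O)cc(CCc7ccccc7)oc6cc51 | intermediate
24 | dioxepine iodide: as 21 with C8a–I | O1[C@H](c2c(I)oc(CCc3ccc(OC)cc3)cc2=O)[C@@H]4O[C@H](c8ccccc8)OC[C@@H]4Oc5cc6c(=O)cc(CCc7ccccc7)oc6cc51 | intermediate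
25 | iodo diol: all-cis dioxepine, C5 (R) 2-iodopyranonyl, C6 (S) OH, C7 (S) CH2OH | O1[C@H](c2c(I)oc(CCc3ccc(OC)cc3)cc2=O)[C@H](O)[C@H](CO)Oc5cc6c(=O)cc(CCc7ccccc7)oc6cc51 | intermediate
26 | iodo aldehyde: all-cis dioxepine, C5 (R) 2-iodopyranonyl, C6 (S) OH, C7 (R) CHO | O1[C@H](c2c(I)oc(CCc3ccc(OC)cc3)cc2=O)[C@H](O)[C@H](C=O)Oc5cc6c(=O)cc(CCc7ccccc7)oc6cc51 | intermediate
27 | alkenylchromium dichloride: as 26 with C8a–CrCl2 | O1[C@H](c2c([Cr](Cl)Cl)oc(CCc3ccc(OC)cc3)cc2=O)[C@H](O)[C@H](C=O)Oc5cc6c(=O)cc(CCc7ccccc7)oc6cc51 | intermediate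
28 | (+)-4'-methoxyaquisinenone G (5R,6S,7R,8S) | COc1ccc(CCc2cc(=O)c3c(o2)[C@@H](O)[C@@H]2Oc4cc5c(=O)cc(CCc6ccccc6)oc5cc4O[C@H]3[C@@H]2O)cc1 | target

Total step count: 16.
Longest linear sequence: 12 steps (steps 1, 2 and 7–16; equally steps 3, 4 and 7–16).

Steps most likely to fail

Step 16. The carbonyl addition may show poor facial selectivity, the aldehyde reacting with its oxygen pseudoequatorial and giving the C8 epimer. The fallback sets C8 by hydride delivery instead of by the C–C bond formation. It sets out from 26: the same cyclisation is run and the C8 epimer of the target F1 is taken on. MnO2 in CH2Cl2 should oxidise only the allylic C8 alcohol, giving the 8-ketone F2. Reduction with NaBH4 and Et2BOMe in THF/MeOH at −78 °C (Narasaka–Prasad conditions, boron chelate with the syn-axial 6-OH, hydride from the open β-face) should give the 6,8-syn diol, which is 28, where the fallback comes back to the route.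

Step 7. Felkin-type attack may compete with chelation control and erode the facial selectivity at C5. The fallback replaces substrate control by reagent control. It sets out from alkoxide 16, which is protonated on aqueous work-up to the C5-epimeric alcohols F3. Dess–Martin periodinane gives the 3-acylpyranone ketone F4. Oxazaborolidine-catalysed (Corey–Bakshi–Shibata) reduction with BH3·SMe2, using (R)-Me-CBS if the aryl-like pyranonyl group acts as the large substituent, should give the (5R)-alcohol F5. Silylation with tBuMe2SiOTf and 2,6-lutidine returns to the route at 17.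

Step 9. The SN2 displacement at the hindered C7 carbinol may stall or give way to elimination. The fallback exchanges the roles of the two ether-forming reactions, so that the difficult C7–O bond is made intramolecularly. It sets out from 16 (protonated to the (5R)-alcohol F5 above) and phenol 14. Phenol 14 is converted with allyl bromide and K2CO3 into 6-allyloxy-7-fluoro-2-(2-phenylethyl)chromone F6. The alkoxide of F5 (NaN(SiMe3)2, THF/DMF) displaces the C7' fluorine of F6 to give the C5 aryl ether F7. Pd(PPh3)4 with morpholine, then pyridinium p-toluenesulfonate in MeOH, remove the allyl and triethylsilyl groups to give the hydroxy phenol F8. An intramolecular Mitsunobu reaction (PPh3, diisopropyl azodicarboxylate, toluene, high dilution) then closes the dioxepine with inversion at C7 and comes back to the route at 21.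

Further compounds

F1 | step 16 | C8 epimer of the target (5R,6S,7R,8R) | COc1ccc(CCc2cc(=O)c3c(o2)[C@H](O)[C@@H]2Oc4cc5c(=O)cc(CCc6ccccc6)oc5cc4O[C@H]3[C@@H]2O)cc1
F2 | step 16 | 8-oxo derivative of the target (5R,6S,7R) | COc1ccc(CCc2cc(=O)c3c(o2)C(=O)[C@@H]2Oc4cc5c(=O)cc(CCc6ccccc6)oc5cc4O[C@H]3[C@@H]2O)cc1
F3 | step 7 | C5-epimeric alcohols from protonation of 16 | OC(c1c(SC)oc(CCc2ccc(OC)cc2)cc1=O)[C@@H]3O[C@H](c4ccccc4)OC[C@H]3O[Si](CC)(CC)CC
F4 | step 7 | C5 ketone, 3-acylpyranone | O=C(c1c(SC)oc(CCc2ccc(OC)cc2)cc1=O)[C@@H]3O[C@H](c4ccccc4)OC[C@H]3O[Si](CC)(CC)CC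
F5 | step 7 | (5R)-alcohol with O7 triethylsilyl ether | O[C@H](c1c(SC)oc(CCc2ccc(OC)cc2)cc1=O)[C@@H]3O[C@H](c4ccccc4)OC[C@H]3O[Si](CC)(CC)CC
F6 | step 9 | 6-allyloxy-7-fluoro-2-(2-phenylethyl)-4H-chromen-4-one | C=CCOc1cc2c(=O)cc(CCc3ccccc3)oc2cc1F
F7 | step 9 | C5–O–C7' aryl ether with 6'-O-allyl and O7 triethylsilyl groups | C=CCOc1cc2c(=O)cc(CCc3ccccc3)oc2cc1O[C@H](c4c(SC)oc(CCc5ccc(OC)cc5)cc4=O)[C@@H]6O[C@H](c7ccccc7)OC[C@H]6O[Si](CC)(CC)CC
F8 | step 9 | C5–O–C7' aryl ether with free 6'-OH and free C7 OH | Oc1cc2c(=O)cc(CCc3ccccc3)oc2cc1O[C@H](c4c(SC)oc(CCc5ccc(OC)cc5)cc4=O)[C@@H]6O[C@H](c7ccccc7)OC[C@H]6O
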